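The ratio of charges is 0.682, the flask against the south run, so I work with the fraction of the charge left, which carries between the two if the loss of starting material is first order.

| flask | starting material | remark | time |
|---|---|---|---|
| south | 2.2 M | run made earlier |  |
| flask | 1.5 M |  | 20 min |

south run (percent of the starting material charged)

| time / min | over-reaction product / % | intermediate B / % | side product A / % | target / % | intermediate A / % | starting material / % |
|---|---|---|---|---|---|---|
| 1.33 | 0.4 | 0.6 | 0.5 | 2.5 | 8.7 | 87.8 |
| 2.50 | 1.2 | 2.3 | 0.7 | 6.5 | 11.1 | 77.2 |
| 4.00 | 3.7 | 4.4 | 0.8 | 11.7 | 12.2 | 67.0 |
| 5.00 | 6.3 | 4.8 | 1.2 | 14.1 | 11.3 | 61.1 |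
| 6.00 | 8.7 | 6.2 | 1.4 | 16.4 | 10.9 | 55.2 |

(scatter of a reading: 0.3 percentage points)

- percent here means starting material units held: one side product B counts as two
- the numbers in the tables scatter by 0.3 percentage points (one standard deviation)
- candidate steps: intermediate A -> target; intermediate A -> side product A; intermediate A <-> intermediate B; target -> over-reaction product; starting material + intermediate B -> side product B; starting material <-> intermediate A

1. the species in which most of what was charged as starting material, at 20 min sits (target / starting material / over-reaction product / intermediate B / intermediate A / side product A)
2. the largest share itself, whichever of these holds it, in percent of the starting material charged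

The south run seems to slow down: starting material loses 0.0917 min⁻¹ of the charge per minute up to 1.33 min, but 0.0590 min⁻¹ from 4.00 min to 6.00 min. Reckoned on the fraction left, the two stretches agree within the scatter:

up to 1.33 min: 0.0978 min⁻¹

from 4.00 min to 6.00 min: 0.0969 min⁻¹

From the last reading I take 0.0990 min⁻¹ as the loss constant, the share of the remaining starting material that goes per minute. For the flask at 20 min:

fraction left = exp(−loss constant × time) = 13.8%

The forecast names over-reaction product at 55%: “The remainder, about 55%, is over-reaction product.” My reckoning gives the starting material left, not that share.

The flask gives over-reaction product at 54.7%, so the forecast holds.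

    intermediate A → target (k = 0.00699 s⁻¹)
    intermediate A → side product A (k = 4.26 × 10⁻⁴ s⁻¹)
    intermediate A ⇌ intermediate B (K = 1.00, k = 0.00287 s⁻¹)
    target → over-reaction product (k = 0.00302 s⁻¹)
    starting material + intermediate B → side product B (k = 3.11 × 10⁻⁴ M⁻¹ s⁻¹)
    starting material ⇌ intermediate A (K = 10.0, k = 0.00167 s⁻¹)

Starting material stands at 13.6% in the flask, beside my 13.8%. Its half-life from the loss constant, 7.00 min, is longer than the 1.7 min of intermediate A by its loss to target alone and the 3.8 min of target by its loss to over-reaction product alone, but against target the factor is 1.84, so the two times are of like size. At 20 min the flask makes target at 0.697 of the rate at which it uses it up. Read at 12 min, the same flask has 30.5% left by the loss constant; the computed value is 30.2%.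

The earlier runs and the new flask were computed for an exercise.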